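**Retrosynthetic overview**
1. The strategy rests on the saturated run C6(H2)–C7(H)(CH3)–C8(H)(CH3)–C9(H)(OH) of the seven-membered ring, between the spiro carbon C5 of dienone ring B and C9a of ring A: C7, C8 and C9 can each be inserted into a C–B bond.
2. C6–C7, C7–C8 and C8–C9: benzylboronate 6 + (S)- then (R)-1-lithioethyl triisopropylbenzoate + chloromethyllithium give boronate 14, with C7 and C8 set by the reagents.
3. C9–C9a: aldehyde 16 + ring-A Grignard reagent 18, with C9 set by Felkin–Anh control.
4. C5–C4a: oxidative para-spirocyclisation of phenol 21 closes the seven-membered ring and dearomatises ring B; desilylation gives target 23.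
5. Ring order: rings A and B are bought as arenes (5-bromo-1,2,3-trimethoxybenzene, syringaldehyde); the seven-membered ring is the only ring made and forms in the penultimate step.

Key step: step 5

Assumption: both sparteine enantiomers are used as commercial ligands and are recovered unchanged; the spiro carbon carries two constitutionally identical dienone arms and is not a stereocentre, so only C7, C8 and C9 need control.

**Route**

Step 1
Reactants: 1 syringaldehyde (4-hydroxy-3,5-dimethoxybenzaldehyde)
Product: 2 4-(benzyloxy)-3,5-dimethoxybenzaldehyde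
Conditions: BnBr, K2CO3, DMF, 60 °C
Reagents that add atoms: benzyl bromide, BrCc1ccccc1
Why: Williamson ether synthesis on the acidic phenoxide; the benzyl ether should survive all organometallic and oxidation steps up to its hydrogenolysis in step 10.

Step 2
Reactants: 2 4-(benzyloxy)-3,5-dimethoxybenzaldehyde
Product: 3 [4-(benzyloxy)-3,5-dimethoxyphenyl]methanol
Conditions: NaBH4, MeOH, 0 °C
Reagents that add atoms: none
Why: Hydride reduction of an aryl aldehyde, with no other reducible group present.

Step 3
Reactants: 3 [4-(benzyloxy)-3,5-dimethoxyphenyl]methanol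
Product: 4 2-(benzyloxy)-5-(bromomethyl)-1,3-dimethoxybenzene
Conditions: PBr3, Et2O, 0 °C
Reagents that add atoms: phosphorus tribromide, BrP(Br)Br
Why: Bromination of a benzylic alcohol through its phosphite ester and bromide displacement; the electron-rich benzylic position reacts at 0 °C and the aryl ethers are inert.

Step 4
Reactants: 4 2-(benzyloxy)-5-(bromomethyl)-1,3-dimethoxybenzene; 5 bis(pinacolato)diboron
Product: 6 2-[4-(benzyloxy)-3,5-dimethoxybenzyl]-4,4,5,5-tetramethyl-1,3,2-dioxaborolane
Conditions: Pd(PPh3)4 (cat.), K2CO3, dioxane, 80 °C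
Reagents that add atoms: none
Why: Miyaura-type borylation of a benzylic bromide: oxidative addition of the C–Br bond to zerovalent palladium, transmetallation with the carbonate-activated diboron reagent and reductive elimination; carbonate is chosen over acetate to avoid substitution of the reactive bromide.

Step 5
Reactants: 6 2-[4-(benzyloxy)-3,5-dimethoxybenzyl]-4,4,5,5-tetramethyl-1,3,2-dioxaborolane; 7 ethyl 2,4,6-triisopropylbenzoate (two portions); 8 chloroiodomethane
Product: 14 2-[(2R,3R)-4-(4-(benzyloxy)-3,5-dimethoxyphenyl)-2,3-dimethylbutyl]-4,4,5,5-tetramethyl-1,3,2-dioxaborolane, via (S)-1-lithioethyl 2,4,6-triisopropylbenzoate 9 (not isolated), via pinacol (R)-1-arylpropan-2-ylboronate 10 (not isolated), via (R)-1-lithioethyl 2,4,6-triisopropylbenzoate 11 (not isolated), via pinacol (2S,3R)-4-aryl-3-methylbutan-2-ylboronate 12 (not isolated), via chloromethyllithium 13 (not isolated)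
Conditions: a) 7, (−)-sparteine, s-BuLi (limiting), Et2O, −78 °C, then 6, −78 → 35 °C; b) mixture added at −78 °C to 7, (+)-sparteine, s-BuLi (limiting), Et2O, then −78 → 35 °C; c) 8, n-BuLi, Et2O/THF, −78 °C → rt
Reagents that add atoms: none
Why: s-BuLi with (−)-sparteine removes the pro-S hydrogen of the OCH2 group of 7 to give the configurationally stable carbenoid 9, which adds to the boron of 6 with retention; on warming, the benzylic group shifts from boron to carbon anti to the departing triisopropylbenzoate (inversion at the carbenoid carbon) to give 10, the same cycle with the (+)-sparteine-derived enantiomer 11 converts 10 into 12 with retention at the migrating carbon, and chloromethyllithium 13 then inserts CH2 with loss of chloride. The closest known reaction type is the iterative lithiation–borylation (assembly-line) homologation of pinacol boronic esters with enantioenriched lithiated triisopropylbenzoates, finished by a Matteson homologation with chloromethyllithium. No ring is closed; the three bonds formed are CH2–C3, C3–C2 and C2–C1 of the butyl chain of 14, which become C6–C7, C7–C8 and C8–C9 of the target. C3 (R) is fixed by the (S)-carbenoid and C2 (R) by the (R)-carbenoid, that is by the reagent alone, because addition to boron and the 1,2-shift are both stereospecific. The step needs one insertion per cycle and a syn relationship of the two methyl groups whatever the substrate bias; the first is secured because boronate formation is fast at −78 °C while migration sets in only on warming, when surplus carbenoid has decomposed, and the second by switching the sparteine enantiomer. Since the two centres are set independently, the minor antipode of each carbenoid should end up mainly in the separable anti diastereomer, so the syn isomer is expected to be enantiomerically purer than either reagent.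

Step 6
Reactants: 14 2-[(2R,3R)-4-(4-(benzyloxy)-3,5-dimethoxyphenyl)-2,3-dimethylbutyl]-4,4,5,5-tetramethyl-1,3,2-dioxaborolane
Product: 15 (2S,3R)-4-[4-(benzyloxy)-3,5-dimethoxyphenyl]-2,3-dimethylbutan-1-ol
Conditions: NaOH, H2O2, THF/H2O, 0 °C → rt
Reagents that add atoms: hydrogen peroxide, OO
Why: Oxidation of the C–B bond by hydroperoxide (1,2-shift of the primary alkyl group from boron to oxygen, then hydrolysis); no stereocentre is touched, and chromatography here should remove benzoate residues and the minor anti diastereomer.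

Step 7
Reactants: 15 (2S,3R)-4-[4-(benzyloxy)-3,5-dimethoxyphenyl]-2,3-dimethylbutan-1-ol
Product: 16 (2S,3R)-4-[4-(benzyloxy)-3,5-dimethoxyphenyl]-2,3-dimethylbutanal
Conditions: Dess–Martin periodinane, CH2Cl2, 0 °C → rt
Reagents that add atoms: none
Why: Dess–Martin oxidation of a primary alcohol under near-neutral conditions, so the epimerisable α-methyl aldehyde is not exposed to base; the crude aldehyde is to be used at once.

Step 8
Reactants: 16 (2S,3R)-4-[4-(benzyloxy)-3,5-dimethoxyphenyl]-2,3-dimethylbutanal; 17 5-bromo-1,2,3-trimethoxybenzene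
Product: 19 (1R,2S,3R)-4-[4-(benzyloxy)-3,5-dimethoxyphenyl]-2,3-dimethyl-1-(3,4,5-trimethoxyphenyl)butan-1-ol, via 3,4,5-trimethoxyphenylmagnesium bromide 18 (not isolated)
Conditions: 17, Mg, THF, 40 °C; then 16, THF, −78 °C; H2O work-up
Reagents that add atoms: none
Why: Grignard formation and Felkin–Anh addition: the aryl nucleophile attacks anti to the branched C3 substituent and past the α-hydrogen, which places the new hydroxyl syn to the C2 methyl group and sets C1 as R; selectivity is expected to be modest and the C1 epimer is to be removed by chromatography.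

Step 9
Reactants: 19 (1R,2S,3R)-4-[4-(benzyloxy)-3,5-dimethoxyphenyl]-2,3-dimethyl-1-(3,4,5-trimethoxyphenyl)butan-1-ol
Product: 20 {[(1R,2S,3R)-4-(4-(benzyloxy)-3,5-dimethoxyphenyl)-2,3-dimethyl-1-(3,4,5-trimethoxyphenyl)butyl]oxy}(tert-butyl)dimethylsilane
Conditions: TBSOTf, 2,6-lutidine, CH2Cl2, −78 → 0 °C
Reagents that add atoms: tert-butyldimethylsilyl trifluoromethanesulfonate, CC(C)(C)[Si](C)(C)OS(=O)(=O)C(F)(F)F
Why: Silylation of a hindered secondary benzylic alcohol with a silyl triflate and a non-nucleophilic base; the ether masks the oxygen nucleophile during the oxidative cyclisation and should survive hydrogenolysis.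

Step 10
Reactants: 20 {[(1R,2S,3R)-4-(4-(benzyloxy)-3,5-dimethoxyphenyl)-2,3-dimethyl-1-(3,4,5-trimethoxyphenyl)butyl]oxy}(tert-butyl)dimethylsilane
Product: 21 4-[(2R,3S,4R)-4-(tert-butyldimethylsilyloxy)-2,3-dimethyl-4-(3,4,5-trimethoxyphenyl)butyl]-2,6-dimethoxyphenol
Conditions: H2 (1 atm), Pd/C (10 wt% Pd on carbon), EtOAc, rt
Reagents that add atoms: none
Why: Catalytic hydrogenolysis of the aryl benzyl ether; in a neutral aprotic solvent the hindered benzylic silyl ether should be cleaved much more slowly than the O-benzyl group.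

Step 11
Reactants: 21 4-[(2R,3S,4R)-4-(tert-butyldimethylsilyloxy)-2,3-dimethyl-4-(3,4,5-trimethoxyphenyl)butyl]-2,6-dimethoxyphenol
Product: 22 (7R,8S,9R)-9-(tert-butyldimethylsilyloxy)-2,3,3',4,5'-pentamethoxy-7,8-dimethyl-6,7,8,9-tetrahydrospiro[benzo[7]annulene-5,1'-cyclohexane]-2',5'-dien-4'-one
Conditions: PhI(OCOCF3)2, CF3CH2OH, −40 °C
Reagents that add atoms: none
Why: Phenol dearomatisation by a trivalent-iodine oxidant: ligand exchange at iodine and two-electron oxidation give a phenoxenium ion, stabilised by its two methoxy groups and the fluorinated solvent, which is captured at its para carbon by C2 of ring A (ortho and para to methoxy groups) in an intramolecular electrophilic aromatic substitution that closes the seven-membered ring as a spirocycle; the silyl ether keeps the carbinol oxygen from competing for the cation.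

Step 12
Reactants: 22 (7R,8S,9R)-9-(tert-butyldimethylsilyloxy)-2,3,3',4,5'-pentamethoxy-7,8-dimethyl-6,7,8,9-tetrahydrospiro[benzo[7]annulene-5,1'-cyclohexane]-2',5'-dien-4'-one
Product: 23 (7R,8S,9R)-9-hydroxy-2,3,3',4,5'-pentamethoxy-7,8-dimethyl-6,7,8,9-tetrahydrospiro[benzo[7]annulene-5,1'-cyclohexane]-2',5'-dien-4'-one
Conditions: Bu4NF, AcOH, THF, 0 °C → rt
Reagents that add atoms: none
Why: Fluoride-mediated desilylation driven by Si–F bond formation; acetic acid buffering keeps the medium near neutral so the cross-conjugated dimethoxydienone and the three stereocentres should be untouched.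

**Compound list**
1 | syringaldehyde (4-hydroxy-3,5-dimethoxybenzaldehyde) | COc1cc(C=O)cc(OC)c1O | starting material
2 | 4-(benzyloxy)-3,5-dimethoxybenzaldehyde | COc1cc(C=O)cc(OC)c1OCc1ccccc1 | intermediate
3 | [4-(benzyloxy)-3,5-dimethoxyphenyl]methanol | COc1cc(CO)cc(OC)c1OCc1ccccc1 | intermediate
4 | 2-(benzyloxy)-5-(bromomethyl)-1,3-dimethoxybenzene | COc1cc(CBr)cc(OC)c1OCc1ccccc1 | intermediate
5 | bis(pinacolato)diboron | CC1(C)OB(OC1(C)C)B1OC(C)(C)C(C)(C)O1 | starting material
6 | 2-[4-(benzyloxy)-3,5-dimethoxybenzyl]-4,4,5,5-tetramethyl-1,3,2-dioxaborolane | COc1cc(CB2OC(C)(C)C(C)(C)O2)cc(OC)c1OCc1ccccc1 | intermediate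
7 | ethyl 2,4,6-triisopropylbenzoate | CCOC(=O)c1c(cc(cc1C(C)C)C(C)C)C(C)C | starting material
8 | chloroiodomethane | ClCI | starting material
9 | (S)-1-lithioethyl 2,4,6-triisopropylbenzoate (formed in the flask) | [Li][C@@H](C)OC(=O)c1c(C(C)C)cc(C(C)C)cc1C(C)C | intermediate
10 | 2-[(2R)-1-(4-(benzyloxy)-3,5-dimethoxyphenyl)propan-2-yl]-4,4,5,5-tetramethyl-1,3,2-dioxaborolane (not isolated) | COc1cc(C[C@@H](C)B2OC(C)(C)C(C)(C)O2)cc(OC)c1OCc1ccccc1 | intermediate
11 | (R)-1-lithioethyl 2,4,6-triisopropylbenzoate (formed in the flask) | [Li][C@H](C)OC(=O)c1c(C(C)C)cc(C(C)C)cc1C(C)C | intermediate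
12 | 2-[(2S,3R)-4-(4-(benzyloxy)-3,5-dimethoxyphenyl)-3-methylbutan-2-yl]-4,4,5,5-tetramethyl-1,3,2-dioxaborolane (not isolated) | COc1cc(C[C@@H](C)[C@H](C)B2OC(C)(C)C(C)(C)O2)cc(OC)c1OCc1ccccc1 | intermediate
13 | chloromethyllithium (formed in the flask) | [Li]CCl | intermediate
14 | 2-[(2R,3R)-4-(4-(benzyloxy)-3,5-dimethoxyphenyl)-2,3-dimethylbutyl]-4,4,5,5-tetramethyl-1,3,2-dioxaborolane | COc1cc(C[C@@H](C)[C@H](C)CB2OC(C)(C)C(C)(C)O2)cc(OC)c1OCc1ccccc1 | intermediate
15 | (2S,3R)-4-[4-(benzyloxy)-3,5-dimethoxyphenyl]-2,3-dimethylbutan-1-ol | COc1cc(C[C@@H](C)[C@H](C)CO)cc(OC)c1OCc1ccccc1 | intermediate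
16 | (2S,3R)-4-[4-(benzyloxy)-3,5-dimethoxyphenyl]-2,3-dimethylbutanal | COc1cc(C[C@@H](C)[C@H](C)C=O)cc(OC)c1OCc1ccccc1 | intermediate
17 | 5-bromo-1,2,3-trimethoxybenzene | COc1cc(Br)cc(OC)c1OC | starting material
18 | 3,4,5-trimethoxyphenylmagnesium bromide (formed in the flask) | COc1cc([Mg]Br)cc(OC)c1OC | intermediate
19 | (1R,2S,3R)-4-[4-(benzyloxy)-3,5-dimethoxyphenyl]-2,3-dimethyl-1-(3,4,5-trimethoxyphenyl)butan-1-ol | COc1cc(C[C@@H](C)[C@H](C)[C@@H](O)c2cc(OC)c(OC)c(OC)c2)cc(OC)c1OCc1ccccc1 | intermediate
20 | tert-butyldimethylsilyl ether of 19 | COc1cc(C[C@@H](C)[C@H](C)[C@@H](O[Si](C)(C)C(C)(C)C)c2cc(OC)c(OC)c(OC)c2)cc(OC)c1OCc1ccccc1 | intermediate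
21 | 4-[(2R,3S,4R)-4-(tert-butyldimethylsilyloxy)-2,3-dimethyl-4-(3,4,5-trimethoxyphenyl)butyl]-2,6-dimethoxyphenol | COc1cc(C[C@@H](C)[C@H](C)[C@@H](O[Si](C)(C)C(C)(C)C)c2cc(OC)c(OC)c(OC)c2)cc(OC)c1O | intermediate
22 | (7R,8S,9R)-9-(tert-butyldimethylsilyloxy)-2,3,3',4,5'-pentamethoxy-7,8-dimethyl-6,7,8,9-tetrahydrospiro[benzo[7]annulene-5,1'-cyclohexane]-2',5'-dien-4'-one | COC1=CC2(C=C(OC)C1=O)C[C@@H](C)[C@H](C)[C@@H](O[Si](C)(C)C(C)(C)C)c1cc(OC)c(OC)c(OC)c12 | intermediate
23 | (7R,8S,9R)-9-hydroxy-2,3,3',4,5'-pentamethoxy-7,8-dimethyl-6,7,8,9-tetrahydrospiro[benzo[7]annulene-5,1'-cyclohexane]-2',5'-dien-4'-one (CNP0288561.1) | COC1=CC2(C=C(OC)C1=O)C[C@@H](C)[C@H](C)[C@@H](O)c1cc(OC)c(OC)c(OC)c12 | target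

**Step count**
Total: 12 steps. Longest linear sequence: 12 steps (1 → 23); the ring-A Grignard reagent is made in the flask within step 8.

**Steps most likely to fail**

Step 5. Telescoping three insertions in the presence of both diamines may erode configurational fidelity at one methyl centre or leave an insertion incomplete, giving mixtures of homologues that are hard to separate. The fallback sets out from boronate 6 and ester 7 and comes back at boronate 14. It replaces the telescoped, diamine-mediated sequence by three isolated homologations with diamine-free carbenoids from purified precursors: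
- Ester 7 is lithiated (s-BuLi, (−)-sparteine, Et2O, −78 °C) and trapped with Me3SnCl to give (S)-1-(trimethylstannyl)ethyl 2,4,6-triisopropylbenzoate F1.
- The same operation with (+)-sparteine gives (R)-1-(trimethylstannyl)ethyl 2,4,6-triisopropylbenzoate F2; both stannanes are solids whose enantiomeric purity can be raised by recrystallisation.
- Tin–lithium exchange of F1 (n-BuLi, Et2O, −78 °C) regenerates carbenoid 9, which with 6 gives boronate 10, now isolated.
- F2 in the same way gives 11 and, with 10, boronate 12, which is isolated and freed from its diastereomer.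
- A separate Matteson homologation (8, n-BuLi, THF, −78 °C) returns to 14.

Step 11. The phenoxenium ion may be diverted before ring A attacks (loss of a benzylic proton to a quinone methide, capture by solvent), or the dienone may undergo acid-promoted aryl migration caused by the trifluoroacetic acid released. The fallback sets out from phenol 21 and comes back at spirodienone 22 and makes no new compound. The phenol is oxidised directly at a carbon anode (undivided cell, constant current, LiClO4 in MeCN/CF3CH2OH, 2,6-lutidine buffer, 0 °C). This is a known way of spirocyclising para-substituted phenols onto tethered electron-rich arenes; it generates the cation by electron transfer at the electrode, without a ligand-exchange step at iodine and without strong acid, so the product stays in a buffered medium.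

Step 8. Facial selectivity in the aryl addition may be poor, because the α-centre distinguishes only a methyl from a branched alkyl group, so much of the material may end up as the C1 epimer. The fallback sets out from aldehyde 16 and comes back at carbinol 19.
- The Grignard addition is run without regard to selectivity, giving 19 together with its epimer (1S,2S,3R)-4-[4-(benzyloxy)-3,5-dimethoxyphenyl]-2,3-dimethyl-1-(3,4,5-trimethoxyphenyl)butan-1-ol F3.
- The mixture is oxidised (Dess–Martin periodinane, CH2Cl2) to (2S,3R)-4-[4-(benzyloxy)-3,5-dimethoxyphenyl]-2,3-dimethyl-1-(3,4,5-trimethoxyphenyl)butan-1-one F4.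
- The ketone is reduced under catalyst control by a Corey–Bakshi–Shibata reduction (tetrahydro-1-methyl-3,3-diphenyl-1H,3H-pyrrolo[1,2-c][1,3,2]oxazaborole of the appropriate hand, BH3·SMe2, THF, −20 °C). With the aryl group as the large substituent the catalyst enantiomer should decide the face reduced, and is chosen to give the (1R) alcohol 19. Substrate-controlled hydride reduction is not used, because Felkin–Anh reduction of this ketone would favour the unwanted anti epimer.

**Further compounds**
F1 | step 5 | (S)-1-(trimethylstannyl)ethyl 2,4,6-triisopropylbenzoate | C[C@H]([Sn](C)(C)C)OC(=O)c1c(C(C)C)cc(C(C)C)cc1C(C)C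
F2 | step 5 | (R)-1-(trimethylstannyl)ethyl 2,4,6-triisopropylbenzoate | C[C@@H]([Sn](C)(C)C)OC(=O)c1c(C(C)C)cc(C(C)C)cc1C(C)C
F0 | step 11 | none | none
F3 | step 8 | (1S,2S,3R)-4-[4-(benzyloxy)-3,5-dimethoxyphenyl]-2,3-dimethyl-1-(3,4,5-trimethoxyphenyl)butan-1-ol | COc1cc(C[C@@H](C)[C@H](C)[C@H](O)c2cc(OC)c(OC)c(OC)c2)cc(OC)c1OCc1ccccc1
F4 | step 8 | (2S,3R)-4-[4-(benzyloxy)-3,5-dimethoxyphenyl]-2,3-dimethyl-1-(3,4,5-trimethoxyphenyl)butan-1-one | COc1cc(C[C@@H](C)[C@H](C)C(=O)c2cc(OC)c(OC)c(OC)c2)cc(OC)c1OCc1ccccc1
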